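The product of the new flask comes from a racemate under a single-handed free catalyst, a kinetic resolution, and its excess hangs on one small correction: the leak, the right-handed part of the product.

all flasks: left-handed substrate 0.0020 M; right-handed substrate 0.0020 M

| flask | solid reagent | free catalyst | added ligand | remark | time |
|---|---|---|---|---|---|
| south-west | 1 equiv | 0.12 mol% | 1.4 µM | run made earlier |  |
| north-east | 1 equiv | 0.12 mol% | 5.6 µM | run made earlier |  |
| west | 1 equiv | 0.06 mol% | 2.8 µM | run made earlier |  |
| flask | 1.00 equiv | 0.12 mol% | 2.8 µM |  | 2.5 min |

| run | time / s | left-handed product / % | right-handed product / % |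
|---|---|---|---|
| south-west | 10.0 | 2 | 0 |
| south-west | 15.0 | 3 | 1 |
| south-west | 25.0 | 5 | 1 |
| south-west | 40.0 | 8 | 0 |
| south-west | 80.0 | 10 | 0 |
| south-west | 120 | 15 | 0 |
| north-east | 20.0 | 2 | 2 |
| north-east | 40.0 | 8 | 0 |
| north-east | 60.0 | 12 | 0 |
| north-east | 80.0 | 13 | 2 |
| north-east | 90.0 | 8 | 0 |
| north-east | 120 | 14 | 0 |
| west | 10.0 | 3 | 1 |
| west | 20.0 | 1 | 1 |
| west | 30.0 | 4 | 0 |
| west | 60.0 | 8 | 0 |
| west | 120 | 13 | 3 |

(scatter of a reading: 1.5 percentage points)

- excess of left-handed product over right-handed product in the product at 8.0 s
- excess of left-handed product over right-handed product in the product at 2.5 min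
- part of the left-handed substrate and right-handed substrate charged together that has reacted at 2.5 min

- free catalyst is single-handed; left-handed substrate and right-handed substrate are mirror images of each other, charged as a racemate, each of them at the stated concentration
- given per volume of solution although it is solid: solid reagent
- at the start none of the solid reagent is in solution
- an excess is the difference of the two amounts in percent of their sum
- an excess is below zero if the other one leads

Excess is one minus twice the leak. One extreme version of the new flask makes no right-handed product: leak nil, excess 100%. The other extreme takes each right-handed reading as real. Pooled over the three runs, that gives 7.86%, the ceiling leak: summed right-handed product as a part of summed product. Its excess is 84.3%. No right-handed reading stands above 3%, a reading scatters by 1.5 percentage points, and readings stop at zero, so scatter swells the pool. Its loading and ligand stay within those of the runs, so the new flask is expected between the extremes. My own reckoning takes half the ceiling, a leak of 3.93%, so an excess of 92.1%.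

The forecast gives 90% at 8.0 s, 89% at 2.5 min and 18% reacted at 2.5 min, holding that “the excess should fall only slightly”. Its late excess stands a little below mine, between the same extremes.

The new flask gives 92.6% at 8.0 s, then 91.5% with 14.8% reacted at 2.5 min.

    free catalyst + left-handed substrate ⇌ catalyst intermediate A (K = 310 M⁻¹, k = 4.40 × 10⁶ M⁻¹ s⁻¹)
    2 free catalyst → spent catalyst (k = 1.70 × 10⁵ M⁻¹ s⁻¹)
    free catalyst + right-handed substrate ⇌ catalyst intermediate B (K = 190 M⁻¹, k = 1.20 × 10⁶ M⁻¹ s⁻¹)
    partner + catalyst intermediate A → free catalyst + left-handed product (k = 1.10 × 10⁵ M⁻¹ s⁻¹)
    free catalyst + added ligand ⇌ idle complex, settled at all times (K = 3.40 × 10⁵ M⁻¹)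
    solid reagent ⇌ partner, rate k6*(cs6 - [partner]) while solid is left; crystals form when [partner] > cs6 (solubility = 0.510 mM, k = 0.220 s⁻¹)
    partner + catalyst intermediate B → free catalyst + right-handed product (k = 6800 M⁻¹ s⁻¹)

Just after the start of the new flask, the partner goes 26 times as fast through catalyst intermediate A as through catalyst intermediate B, so 3.65% of its use at that moment makes right-handed product. In the product standing in the new flask at 2.5 min the leak is 4.25%, with less of the left-handed substrate left than of the right-handed substrate, 72% against 99%.

The neighbour flask, at 0.03 mol% of free catalyst, lies below the loadings of the runs; half the ceiling leak, 3.93%, carried there unchanged, gives an excess of 92.1%. Computed, that neighbour gives 92.0% at 2.5 min, with 9.74% reacted.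

The numbers in the tables are calculated with made-up constants, noise included.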